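The earlier runs and the new flask are simulated on assumed constants; the scatter is artificial.

Time first: the flask stands 40 h with 8.9 mM of G, less G than either earlier run, and I want to know how much of that time it uses.

| setting | south-west | west | flask |
|---|---|---|---|
| D | 2.7 M | 2.7 M | 2.7 M |
| G | 12 mM | 20 mM | 8.9 mM |
| remark | run made earlier | run made earlier |  |
| time |  |  | 40 h |

- south-west (time / h: D / %, Z / %, J / %): 2.00: 32.8, 36.6, 4.1; 4.00: 19.5, 56.0, 3.3; 6.00: 10.5, 65.8, 2.4; 12.0: 0.5, 81.0, 0.2; 25.0: 0.3, 80.4, 0
- west (time / h: D / %, Z / %, J / %): 2.00: 32.8, 34.4, 5.8; 4.00: 18.7, 56.4, 2.7; 6.00: 11.0, 67.6, 0.2; 12.0: 1.5, 79.7, 0; 25.0: 2.8, 83.2, 0.7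

(standard deviation of a reading: 1 percentage point)

- why nothing more happens at 40 h, or that something still does (it is still moving / forward and back rates have come level / all of D has reacted)
- conversion of D at 40 h
- amount of Z at 40 h, in percent of the D charged

- the reaction counts as stopped when no species that holds the D changes by six tenths of a point or more over the second half of the time

In the first instants the south-west run loses D fast: at 2.00 h D is down to 32.8%, Z is already 36.6% and J is small at 4.1%. The middle goes more evenly, so I read the pace there. From 2.00 h to 6.00 h D falls to 10.5%, which gives my tail half-life, the time D takes to halve once the first rush is over 2.43 h. It is an apparent first-order half-life, read with the scatter of the readings.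

Now I put it back in. From the west run's 32.8%, it gives 10.5% at 6.00 h, and the west run reads 11.0%, within the scatter, with 1.67 times the G. So I carry the pace to the flask, although its G lies below both runs.

For the end, I count on from the south-west run's 6.00 h reading. At 20.0 h I reckon D in the flask at 0.195%, inside the stopping limit, and at 40 h at <0.001%. So I expect D used up, with that <0.001% left, and the flask stopped. The four late Z readings average 81.1%, which is my figure for Z.

The forecast answers all of D has reacted, with conversion 99.5%, lower than mine, and Z 81.5%, a little above mine. It holds that “the rate barely depends on G here”.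

The flask gives all of D has reacted, with conversion >99.9% and Z 82.0%. At 20.0 h it has D 0.216%, against my 0.195%.

    J → Z (k = 8.00 × 10⁻⁴ s⁻¹)
    D + G ⇌ J + G, rate k2*[D]*[G] forward; the back reaction follows from the equilibrium constant (K = 0.140, k = 0.190 M⁻¹ s⁻¹)
    J + G ⇌ E + G, rate k3*[G]*[J] forward; the back reaction follows from the equilibrium constant (K = 3.90, k = 0.920 M⁻¹ s⁻¹)
    D → Q (k = 2.30 × 10⁻⁵ s⁻¹)

The plateau of Z is the forecast's step that carried the weight, and in the flask it rests on material coming back. E, which was not among the readings, holds 10.6% of the D charged in the flask at 4.00 h. In the run of this flask without the step from E back to J, Z ends at 8.63% rather than 82.0%. The flask's Z moves by 5 points with G down at 1.31 mM, or with the reading brought forward to 9.99 h.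

Read at 10 h, the same flask should hold D 3.35% by the tail half-life. It holds 3.59%, with Z at 77.1%.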